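**Plan**
- Cuts: C4=CH2 (Wittig), C1–H (hydride), both C2–CH3 bonds (enolate methylations) and C3–C1′ (conjugate addition), leading to a p-quinone monoketal, a C21 Grignard reagent and iodomethane. The chain is cut at C5′–C6′ (sulfone alkylation) and at C4′–C5′ and C3′–CH3 (carboalumination and hydroxymethylation of but-3-yn-1-ol).
- Enabling feature: ring carbons C1 (carbinol) and C4 (C=CH2) are para, like the carbonyl and ketal carbons of 4,4-dimethoxycyclohexadienone; its α carbon becomes C2 (CMe2) and its β carbon becomes C3 (chain-bearing CH).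
- Forward: no ring is closed, the carbocycle being the dearomatised ring of 4-methoxyphenol. The C21 chain is built from farnesyl bromide and a C6 allylic bromide, turned into its Grignard reagent and joined to the ring in one copper-catalysed three-component step, after which C2, C1 and C4 are adjusted.
- Stereochemistry: C3 from the chiral copper catalyst (desymmetrisation of the flat dienone); C1 from hydride delivery anti to the C3 chain; the E alkenes from syn-carboalumination and from farnesyl bromide.

Key step: step 11

Remarks
- Locants in the comments follow the target: ring C1 (carbinol), C2 (CMe2), C3 (CH with chain), C4 (C=CH2), C5, C6; chain C1′–C16′ counted from the ring. "C21 tetraenyl" means (3E,7E,11E)-3,8,12,16-tetramethylheptadeca-3,7,11,15-tetraen-1-yl.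
- Assumption: the sense of induction of the ferrocenyl diphosphine on dienone 2 cannot be read from the ligand descriptor with certainty. The antipode written, (RP)-1-[(R)-α-(dimethylamino)-2-(diphenylphosphino)benzyl]-2-(diphenylphosphino)ferrocene, C43H39FeNP2 (Taniaphos type), is taken to give (5S)-19; its mirror image is used if a trial run with a simple Grignard reagent shows the opposite sense.

Step 1
Reactants: 1 4-methoxyphenol
Product: 2 4,4-dimethoxycyclohexa-2,5-dien-1-one
Conditions: PhI(OAc)2 (1.1 equiv), MeOH, 0 °C → rt
Reagents that add atoms: methanol, CO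
Why: Oxidative dearomatisation, in which the hypervalent iodine reagent oxidises the phenol to a para-quinoid cation that methanol traps at the methoxy-bearing carbon, gives the symmetric monoketal whose carbonyl, α, β and ketal carbons carry the oxidation pattern of target C1, C2, C3 and C4.

Step 2
Reactants: 3 but-3-yn-1-ol
Product: 4 (but-3-yn-1-yloxy)(tert-butyl)dimethylsilane
Conditions: TBSCl, imidazole, CH2Cl2, 0 °C → rt
Reagents that add atoms: tert-butyldimethylsilyl chloride, CC(C)(C)[Si](C)(C)Cl
Why: Silyl ether formation under imidazole catalysis protects the hydroxyl against Me3Al and against the later sulfone-anion and hydride steps.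

Step 3
Reactants: 4 (but-3-yn-1-yloxy)(tert-butyl)dimethylsilane
Product: 7 (E)-5-(tert-butyldimethylsilyloxy)-3-methylpent-2-en-1-ol, via alkenyldimethylalane 5 (not isolated), via lithium alkenylalanate 6 (not isolated)
Conditions: Me3Al (2.5 equiv), Cp2ZrCl2 (0.25 equiv), CH2Cl2, 0 °C → rt; volatiles removed; n-BuLi, THF/hexane, −78 → 0 °C; (CH2O)n, rt; aq. potassium sodium tartrate
Reagents that add atoms: trimethylaluminium, C[Al](C)C; formaldehyde (as paraformaldehyde), C=O
Why: Zirconium-catalysed carboalumination (Negishi) adds methyl and aluminium syn across the terminal alkyne with aluminium on the terminal carbon, and the derived alanate is hydroxymethylated by formaldehyde with retention, which sets the E geometry of C3′=C4′ and adds C5′.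

Step 4
Reactants: 7 (E)-5-(tert-butyldimethylsilyloxy)-3-methylpent-2-en-1-ol
Product: 8 (E)-[(5-bromo-3-methylpent-3-en-1-yl)oxy](tert-butyl)dimethylsilane
Conditions: CBr4, PPh3, CH2Cl2, −20 → 0 °C
Reagents that add atoms: carbon tetrabromide, BrC(Br)(Br)Br
Why: Appel bromination converts the primary allylic alcohol into the bromide under neutral conditions that spare the silyl ether and should not scramble the alkene.

Step 5
Reactants: 9 (2E,6E)-farnesyl bromide
Product: 10 (2E,6E)-farnesyl phenyl sulfone
Conditions: PhSO2Na, DMF, rt
Reagents that add atoms: sodium benzenesulfinate, [Na+].[O-]S(=O)c1ccccc1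
Why: SN2 S-alkylation of the sulfinate by the primary allylic bromide gives the allylic sulfone that later makes C1 of the farnesyl unit nucleophilic, with both E alkenes untouched.

Step 6
Reactants: 10 (2E,6E)-farnesyl phenyl sulfone; 8 (E)-[(5-bromo-3-methylpent-3-en-1-yl)oxy](tert-butyl)dimethylsilane
Product: 12 tert-butyldimethyl{[(3E,7E,11E)-3,8,12,16-tetramethyl-6-(phenylsulfonyl)heptadeca-3,7,11,15-tetraen-1-yl]oxy}silane (racemic at C6), via lithiated sulfone 11 (not isolated)
Conditions: n-BuLi, THF/DMPU, −78 °C; then 8, −78 → −20 °C
Reagents that add atoms: none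
Why: Biellmann-type sulfone alkylation, in which the sulfonyl-stabilised allylic carbanion attacks the primary allylic bromide through its α carbon in an SN2 displacement, forms C5′–C6′, and the sulfonyl-bearing centre, formed racemic, is erased in step 7.

Step 7
Reactants: 12 the C6-phenylsulfonyl C21 silyl ether
Product: 13 tert-butyldimethyl[(C21 tetraenyl)oxy]silane
Conditions: LiEt3BH (2 equiv), PdCl2(dppp) (5 mol %), THF, 0 °C
Reagents that add atoms: none
Why: Palladium-catalysed reductive desulfonylation, in which zerovalent palladium generated from the precatalyst ionises the allylic sulfone to a π-allyl complex of divalent palladium and hydride is delivered to the less substituted terminus, should leave the trisubstituted alkene in place with E geometry and the silyl ether intact.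

Step 8
Reactants: 13 tert-butyldimethyl[(C21 tetraenyl)oxy]silane
Product: 14 (3E,7E,11E)-3,8,12,16-tetramethylheptadeca-3,7,11,15-tetraen-1-ol
Conditions: TBAF, THF, rt
Reagents that add atoms: none
Why: Fluoride-induced desilylation, driven by the strong Si–F bond, frees the primary alcohol without affecting the tetraene.

Step 9
Reactants: 14 the C21 tetraenol
Product: 15 (6E,10E,14E)-17-bromo-2,6,10,15-tetramethylheptadeca-2,6,10,14-tetraene (C21 tetraenyl bromide)
Conditions: CBr4, PPh3, CH2Cl2, 0 °C
Reagents that add atoms: carbon tetrabromide, BrC(Br)(Br)Br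
Why: Appel bromination (SN2 displacement of the oxyphosphonium group) turns the homoallylic primary alcohol into the bromide under neutral conditions that neither isomerise nor add to the alkenes.

Step 10
Reactants: 15 C21 tetraenyl bromide
Product: 16 C21 tetraenylmagnesium bromide (Et2O solution, titrated and used at once)
Conditions: Mg turnings (activated with BrCH2CH2Br), Et2O, gentle reflux then rt
Reagents that add atoms: magnesium, [Mg]
Why: Grignard formation by magnesium insertion into the primary C–Br bond is reliable for homoallylic bromides, and keeping the reagent at or below room temperature and using it directly prevents the slow homoallyl–cyclopropylcarbinyl equilibrium from eroding the C3′=C4′ geometry.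

Step 11
Reactants: 2 4,4-dimethoxycyclohexa-2,5-dien-1-one; 16 C21 tetraenylmagnesium bromide; 17 iodomethane
Product: 19 (5S,6S)-4,4-dimethoxy-6-methyl-5-(C21 tetraenyl)cyclohex-2-en-1-one, via bromomagnesium dienolate 18 (not isolated)
Conditions: CuBr·SMe2 (5 mol %), ferrocenyl diphosphine C43H39FeNP2 (6 mol %), t-BuOMe/CH2Cl2, −78 °C, 16 added over 2 h to 2 (1.1 equiv); then DMPU, MeI (excess), −78 → 0 °C; aq. NH4Cl, chromatography on Et3N-deactivated silica
Reagents that add atoms: iodomethane (17), CI
Why: Transmetalation of 16 to the diphosphine-bound monovalent copper bromide gives an alkylcopper species that binds one enone arm of 2 as a π-complex, passes through a trivalent copper σ-enolate and reductively eliminates to form C3–C1′, releasing bromomagnesium dienolate 18, which iodomethane then C-methylates in the presence of DMPU to form C2–CH3. The closest known reaction types are the copper/ferrocenyl-diphosphine-catalysed conjugate addition of Grignard reagents to cyclic enones and the copper-catalysed enantioselective addition of organozinc reagents to 4,4-dialkoxycyclohexadienones, each combined with alkylation of the metal enolate. No ring is closed, the six-membered ring being that of the dienone. The chain-bearing centre (5S in 19, target C3) is set by the chiral copper complex, which must pick one of the two enantiotopic faces of an enone arm on a flat symmetric substrate, while the methyl-bearing centre (6S) is set by the substrate, iodomethane approaching the enolate anti to the adjacent chain, and is removed again in step 12. The step needs 1,4- over 1,2-addition and single over double addition: the first is secured by ligand-accelerated copper catalysis at −78 °C with slow addition of 16, the second by the adduct staying masked as enolate 18 until all Grignard reagent is consumed and by the slight excess of 2. The product is kept away from acid, because loss of methanol would aromatise it.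

Step 12
Reactants: 19 (5S,6S)-4,4-dimethoxy-6-methyl-5-(C21 tetraenyl)cyclohex-2-en-1-one; 17 iodomethane
Product: 21 (5S)-4,4-dimethoxy-6,6-dimethyl-5-(C21 tetraenyl)cyclohex-2-en-1-one, via lithium dienolate 20 (not isolated)
Conditions: LiN(iPr)2 (1.2 equiv), THF, −78 °C; MeI (5 equiv), DMPU, −78 → 0 °C
Reagents that add atoms: iodomethane (17), CI
Why: Kinetic enolate alkylation works here because LiN(iPr)2 can deprotonate 19 only at C6 (C4 bears no hydrogen), and C-methylation of the cross-conjugated lithium dienolate creates the gem-dimethyl carbon (target C2), which deletes the C6 stereocentre and removes the hydrogen whose loss together with methanol would aromatise the ring.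

Step 13
Reactants: 21 (5S)-4,4-dimethoxy-6,6-dimethyl-5-(C21 tetraenyl)cyclohex-2-en-1-one
Product: 22 (3S)-4,4-dimethoxy-2,2-dimethyl-3-(C21 tetraenyl)cyclohexan-1-one
Conditions: [(Ph3P)CuH]6 (0.35 equiv of hexamer), degassed benzene, H2O (5 equiv), rt
Reagents that add atoms: none
Why: Stryker conjugate reduction, in which the copper hydride delivers hydride to the β carbon of the enone and water protonates the copper enolate, is chemoselective for the conjugated alkene over the four isolated trisubstituted alkenes, leaves the ketal alone and creates no stereocentre.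

Step 14
Reactants: 22 (3S)-4,4-dimethoxy-2,2-dimethyl-3-(C21 tetraenyl)cyclohexan-1-one
Product: 23 (1S,3S)-4,4-dimethoxy-2,2-dimethyl-3-(C21 tetraenyl)cyclohexan-1-ol
Conditions: NaBH4, MeOH, −20 → 0 °C; chromatographic removal of the minor C1 epimer
Reagents that add atoms: none
Why: In this diastereoselective hydride reduction borohydride is expected to attack the carbonyl on the face opposite the C3 chain, which in the chair with that chain equatorial is the axial trajectory (the equatorial one being shielded by the axial C2 methyl), so the new (1S) carbinol is cis to the chain, and the minor epimer is removed here because after step 15 epimerisation at C3 would turn it into the enantiomer of 24.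

Step 15
Reactants: 23 (1S,3S)-4,4-dimethoxy-2,2-dimethyl-3-(C21 tetraenyl)cyclohexan-1-ol
Product: 24 (2S,4S)-4-hydroxy-3,3-dimethyl-2-(C21 tetraenyl)cyclohexan-1-one
Conditions: PPTS (0.2 equiv), acetone/H2O 10:1, rt → 40 °C
Reagents that add atoms: water, O
Why: Acid-catalysed ketal hydrolysis through the oxocarbenium ion proceeds under pyridinium tosylate buffering too mild to protonate the trisubstituted alkenes, and the chain-bearing carbon, now α to a ketone, sits in the 1,3-cis arrangement taken to be the more stable one, so it should not drift.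

Step 16
Reactants: 24 (2S,4S)-4-hydroxy-3,3-dimethyl-2-(C21 tetraenyl)cyclohexan-1-one
Product: 25 achilleol A, (1S,3R)-2,2-dimethyl-4-methylidene-3-(C21 tetraenyl)cyclohexan-1-ol
Conditions: Ph3PCH3Br (4 equiv), KOt-Bu (3.8 equiv), THF, 0 °C → reflux
Reagents that add atoms: methyltriphenylphosphonium bromide, C[P+](c1ccccc1)(c1ccccc1)c1ccccc1.[Br-]
Why: Wittig methylenation with excess ylide (one equivalent being held as the C1 alkoxide) converts the C4 ketone into the exocyclic methylidene without touching C1, and any base-induced equilibration at C3 would at worst give a separable diastereomer.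

**Compound list**
1 | 4-methoxyphenol | COc1ccc(O)cc1 | starting material
2 | 4,4-dimethoxycyclohexa-2,5-dien-1-one | COC1(OC)C=CC(=O)C=C1 | intermediate
3 | but-3-yn-1-ol | C#CCCO | starting material
4 | (but-3-yn-1-yloxy)(tert-butyl)dimethylsilane | C#CCCO[Si](C)(C)C(C)(C)C | intermediate
5 | (E)-[4-(tert-butyldimethylsilyloxy)-2-methylbut-1-en-1-yl]dimethylalane | C[Al](C)/C=C(\C)CCO[Si](C)(C)C(C)(C)C | intermediate (not isolated)
6 | lithium (E)-butyl[4-(tert-butyldimethylsilyloxy)-2-methylbut-1-en-1-yl]dimethylalanate | [Li+].CCCC[Al-](C)(C)/C=C(\C)CCO[Si](C)(C)C(C)(C)C | intermediate (not isolated)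
7 | (E)-5-(tert-butyldimethylsilyloxy)-3-methylpent-2-en-1-ol | OC/C=C(\C)CCO[Si](C)(C)C(C)(C)C | intermediate
8 | (E)-[(5-bromo-3-methylpent-3-en-1-yl)oxy](tert-butyl)dimethylsilane | BrC/C=C(\C)CCO[Si](C)(C)C(C)(C)C | intermediate
9 | (2E,6E)-farnesyl bromide, (2E,6E)-1-bromo-3,7,11-trimethyldodeca-2,6,10-triene | BrC/C=C(\C)CC/C=C(\C)CCC=C(C)C | starting material
10 | (2E,6E)-farnesyl phenyl sulfone | O=S(=O)(C/C=C(\C)CC/C=C(\C)CCC=C(C)C)c1ccccc1 | intermediate
11 | α-lithio-(2E,6E)-farnesyl phenyl sulfone | [Li]C(/C=C(\C)CC/C=C(\C)CCC=C(C)C)S(=O)(=O)c1ccccc1 | intermediate (not isolated)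
12 | tert-butyldimethyl{[(3E,7E,11E)-3,8,12,16-tetramethyl-6-(phenylsulfonyl)heptadeca-3,7,11,15-tetraen-1-yl]oxy}silane, racemic at C6 | CC(C)=CCC/C(C)=C/CC/C(C)=C/C(C/C=C(\C)CCO[Si](C)(C)C(C)(C)C)S(=O)(=O)c1ccccc1 | intermediate
13 | tert-butyldimethyl{[(3E,7E,11E)-3,8,12,16-tetramethylheptadeca-3,7,11,15-tetraen-1-yl]oxy}silane | CC(C)=CCC/C(C)=C/CC/C(C)=C/CC/C=C(\C)CCO[Si](C)(C)C(C)(C)C | intermediate
14 | (3E,7E,11E)-3,8,12,16-tetramethylheptadeca-3,7,11,15-tetraen-1-ol | CC(C)=CCC/C(C)=C/CC/C(C)=C/CC/C=C(\C)CCO | intermediate
15 | (6E,10E,14E)-17-bromo-2,6,10,15-tetramethylheptadeca-2,6,10,14-tetraene | BrCC/C(C)=C/CC/C=C(\C)CC/C=C(\C)CCC=C(C)C | intermediate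
16 | [(3E,7E,11E)-3,8,12,16-tetramethylheptadeca-3,7,11,15-tetraen-1-yl]magnesium bromide | Br[Mg]CC/C(C)=C/CC/C=C(\C)CC/C=C(\C)CCC=C(C)C | intermediate
17 | iodomethane | CI | starting material
18 | bromomagnesium (3S)-4,4-dimethoxy-3-(C21 tetraenyl)cyclohexa-1,5-dien-1-olate | COC1(OC)C=CC(O[Mg]Br)=C[C@@H]1CC/C(C)=C/CC/C=C(\C)CC/C=C(\C)CCC=C(C)C | intermediate (not isolated)
19 | (5S,6S)-4,4-dimethoxy-6-methyl-5-[(3E,7E,11E)-3,8,12,16-tetramethylheptadeca-3,7,11,15-tetraen-1-yl]cyclohex-2-en-1-one (5,6-trans) | COC1(OC)C=CC(=O)[C@@H](C)[C@@H]1CC/C(C)=C/CC/C=C(\C)CC/C=C(\C)CCC=C(C)C | intermediate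
20 | lithium (3S)-4,4-dimethoxy-2-methyl-3-(C21 tetraenyl)cyclohexa-1,5-dien-1-olate | COC1(OC)C=CC(O[Li])=C(C)[C@@H]1CC/C(C)=C/CC/C=C(\C)CC/C=C(\C)CCC=C(C)C | intermediate (not isolated)
21 | (5S)-4,4-dimethoxy-6,6-dimethyl-5-[(3E,7E,11E)-3,8,12,16-tetramethylheptadeca-3,7,11,15-tetraen-1-yl]cyclohex-2-en-1-one | COC1(OC)C=CC(=O)C(C)(C)[C@@H]1CC/C(C)=C/CC/C=C(\C)CC/C=C(\C)CCC=C(C)C | intermediate
22 | (3S)-4,4-dimethoxy-2,2-dimethyl-3-[(3E,7E,11E)-3,8,12,16-tetramethylheptadeca-3,7,11,15-tetraen-1-yl]cyclohexan-1-one | COC1(OC)CCC(=O)C(C)(C)[C@@H]1CC/C(C)=C/CC/C=C(\C)CC/C=C(\C)CCC=C(C)C | intermediate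
23 | (1S,3S)-4,4-dimethoxy-2,2-dimethyl-3-[(3E,7E,11E)-3,8,12,16-tetramethylheptadeca-3,7,11,15-tetraen-1-yl]cyclohexan-1-ol (1,3-cis) | COC1(OC)CC[C@H](O)C(C)(C)[C@@H]1CC/C(C)=C/CC/C=C(\C)CC/C=C(\C)CCC=C(C)C | intermediate
24 | (2S,4S)-4-hydroxy-3,3-dimethyl-2-[(3E,7E,11E)-3,8,12,16-tetramethylheptadeca-3,7,11,15-tetraen-1-yl]cyclohexan-1-one | O=C1CC[C@H](O)C(C)(C)[C@@H]1CC/C(C)=C/CC/C=C(\C)CC/C=C(\C)CCC=C(C)C | intermediate
25 | achilleol A, (1S,3R)-2,2-dimethyl-4-methylidene-3-[(3E,7E,11E)-3,8,12,16-tetramethylheptadeca-3,7,11,15-tetraen-1-yl]cyclohexan-1-ol | C=C1CC[C@H](O)C(C)(C)[C@@H]1CC/C(C)=C/CC/C=C(\C)CC/C=C(\C)CCC=C(C)C | target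

**Step count and risks**
Total step count: 16. Longest linear sequence: 14 steps (but-3-yn-1-ol 3 to achilleol A 25; steps 2–4 and 6–16).

The three steps most likely to fail:

1. Step 11. Direct 1,2-addition of the Grignard reagent may outrun the catalysed pathway, the catalyst may discriminate poorly between the enantiotopic faces of an enone arm with this long-chain reagent, or C-methylation of the magnesium enolate may be slow. The fallback is the known organozinc addition to this dienone class. It sets out from Grignard reagent 16: transmetalation with ZnCl2 (0.5 equiv) in Et2O and removal of the magnesium halide as its 1,4-dioxane complex would give salt-free bis(C21 tetraenyl)zinc F1. Its addition to dienone 2 under Cu(OTf)2 (2 mol %) and a BINOL-derived phosphoramidite carrying an N,N-bis(1-phenylethyl)amino group (antipode fixed by trial) in toluene at −25 °C would give the alkylzinc dienolate F2. This is methylated in the same flask with iodomethane 17 and HMPA, and the route is rejoined at 19. The price is that only one of the two chains on zinc is transferred.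

2. Step 14. Facial selectivity of hydride delivery may be poor if the chair with the C3 chain axial is populated, because then both faces of the carbonyl are hindered. The fallback replaces substrate control by reagent control: Corey–Bakshi–Shibata reduction of 22 with the (R)-2-methyl oxazaborolidine and catecholborane in toluene at −40 °C, catecholborane being chosen over BH3 to spare the alkenes. The catalyst distinguishes the quaternary C2 flank from the CH2 flank and, by the usual large/small model, should give the (1S) carbinol. It sets out from 22, returns at 23 and makes no new compound (F0).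

3. Step 16. The basic ylide may enolise the α-branched ketone instead of adding to it, returning ketone or epimerising C3. The fallback is a two-stage Peterson olefination from 24. The weakly basic organocerium reagent from Me3SiCH2Li and CeCl3 (THF, −78 °C) should add to the carbonyl to give the β-hydroxysilane (1S,3S)-2,2-dimethyl-3-(C21 tetraenyl)-4-[(trimethylsilyl)methyl]cyclohexane-1,4-diol F3. KH in THF then triggers syn-elimination of silanolate, which rejoins the route at 25.

Further compounds
F1 | step 11 | bis[(3E,7E,11E)-3,8,12,16-tetramethylheptadeca-3,7,11,15-tetraen-1-yl]zinc | CC(C)=CCC/C(C)=C/CC/C(C)=C/CC/C=C(\C)CC[Zn]CC/C(C)=C/CC/C=C(\C)CC/C=C(\C)CCC=C(C)C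
F2 | step 11 | (C21 tetraenyl)zinc (3S)-4,4-dimethoxy-3-(C21 tetraenyl)cyclohexa-1,5-dien-1-olate | COC1(OC)C=CC(O[Zn]CC/C(C)=C/CC/C=C(\C)CC/C=C(\C)CCC=C(C)C)=C[C@@H]1CC/C(C)=C/CC/C=C(\C)CC/C=C(\C)CCC=C(C)C
F0 | step 14 | none | none
F3 | step 16 | (1S,3S)-2,2-dimethyl-3-[(3E,7E,11E)-3,8,12,16-tetramethylheptadeca-3,7,11,15-tetraen-1-yl]-4-[(trimethylsilyl)methyl]cyclohexane-1,4-diol (C4 epimer mixture) | C[Si](C)(C)CC1(O)CC[C@H](O)C(C)(C)[C@@H]1CC/C(C)=C/CC/C=C(\C)CC/C=C(\C)CCC=C(C)C
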